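**Plan**

- Locants: flavanone numbering for the chromanone (O1, C2 phenyl carbon, C4 ketone, C4a=C8a, C5 to C8); C1' (OCH2), C2' (CH) and C3' (CMe2) for the bridge. The enabling feature is the tertiary carbinol C5 bonded to C2', whose neighbour C1' is held by the C6 oxygen. The tetrahydrofuran ring O–C1'–C2'–C5–C6 on the bicyclo[2.2.2]octenone (C5, C6, C7, C8, C8a, C4a, C2', C3') is therefore an aldol adduct of a C1' aldehyde onto a C5 ketone, locked as a lactol and taken down one oxidation level.
- Retrosynthesis, in order: C1'–H (lactol reduction); C2'–C5 and O–C1' together (aldol addition and lactolisation of a 1,1-dimethyl-3-oxopropyl arm on C8); C1'=O (Wacker oxidation of a vinyl group); C6–CH3; C8–C3' (dearomatising reverse prenylation); C2–phenyl (conjugate addition to a chromone); chromone C2 and the C8 methyl back to a commercial acetophenone.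
- Forward: the pyranone ring C is closed on the aromatic ring A and the phenyl group is added. Ring A is then dearomatised at C8 and at C6. The carbocyclic bridge and the tetrahydrofuran close together in the key step.
- Stereochemistry: C2 from Pd(OCOCF3)2 with a chiral pyridine–oxazoline; C8 from [Ir(cod)Cl]2 with a chiral phosphoramidite; C6 from methylation anti to the C8 arm; C5 and C2' from the geometry of the cage under reversible conditions.

Key step: step 12

Remark: the ligand enantiomers named in steps 6 and 8 are assumed to give (2R) and (8R); this has to be settled by experiment, and the mirror-image ligand is used if a catalyst shows the opposite sense.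
Remark: acetophenone 1 (2'-hydroxy-4',5',6'-trimethoxyacetophenone) is taken as commercially available.

**Route**

Step 1
Reactants: 1 1-(6-hydroxy-2,3,4-trimethoxyphenyl)ethan-1-one
Product: 2 1-(3-bromo-2-hydroxy-4,5,6-trimethoxyphenyl)ethan-1-one
Conditions: NBS (1.05 equiv), MeCN, 0 → 25 °C
Reagents that add atoms: N-bromosuccinimide, O=C1CCC(=O)N1Br
Why: Electrophilic aromatic bromination of a phenol; the ring has a single unsubstituted carbon, ortho to the free hydroxyl, so the halogen can enter only at the position that becomes C8.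

Step 2
Reactants: 2 1-(3-bromo-2-hydroxy-4,5,6-trimethoxyphenyl)ethan-1-one
Product: 3 1-(2-hydroxy-4,5,6-trimethoxy-3-methylphenyl)ethan-1-one
Conditions: MeB(OH)2 (3 equiv), Pd(OAc)2 (5 mol %), SPhos (10 mol %), K3PO4 (3 equiv), toluene/H2O (10:1), 100 °C
Reagents that add atoms: methylboronic acid, CB(O)O
Why: Suzuki–Miyaura cross-coupling with a methylboron reagent; SPhos is suited to hindered, electron-rich aryl bromides and the free phenol is carried as its phenoxide.

Step 3
Reactants: 3 1-(2-hydroxy-4,5,6-trimethoxy-3-methylphenyl)ethan-1-one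
Product: 5 5,6,7-trimethoxy-8-methyl-4H-chromen-4-one, via enaminone 4 (not isolated)
Conditions: Me2NCH(OMe)2 (3 equiv), toluene, 100 °C; then 2 M HCl, CH2Cl2, 40 °C
Reagents that add atoms: N,N-dimethylformamide dimethyl acetal, COC(OC)N(C)C
Why: Standard chromone synthesis: condensation of the methyl ketone with the formamide acetal gives enaminone 4, and acid closes the pyranone through the only ortho hydroxyl with loss of dimethylamine, which places O1 next to the methyl-bearing C8 without any regiochemical choice.

Step 4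
Reactants: 5 5,6,7-trimethoxy-8-methyl-4H-chromen-4-one
Product: 6 5,6,7-trihydroxy-8-methyl-4H-chromen-4-one
Conditions: BBr3 (6 equiv), CH2Cl2, −78 → 25 °C; then MeOH, H2O
Reagents that add atoms: none
Why: Lewis-acid cleavage of aryl methyl ethers; the chromone has no stereocentre and is stable to BBr3, so the protecting groups are exchanged before C2 is created.

Step 5
Reactants: 6 5,6,7-trihydroxy-8-methyl-4H-chromen-4-one
Product: 7 5,7-dihydroxy-6-[(4-methoxyphenyl)methoxy]-8-methyl-4H-chromen-4-one
Conditions: NaH (2.05 equiv), degassed DMF, 0 °C; then 4-MeOC6H4CH2Cl (1.0 equiv), 0 → 25 °C; 1 M HCl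
Reagents that add atoms: 4-methoxybenzyl chloride, COc1ccc(CCl)cc1
Why: Williamson etherification of a catecholate-type dianion at its more basic oxygen: the 7-oxide is delocalised into the pyranone carbonyl whereas the 6-oxide is not, so one equivalent of the benzyl chloride should alkylate O6, and the chelated 5-OH stays protonated.

Step 6
Reactants: 7 5,7-dihydroxy-6-[(4-methoxyphenyl)methoxy]-8-methyl-4H-chromen-4-one; 8 phenylboronic acid
Product: 9 (2R)-5,7-dihydroxy-6-[(4-methoxyphenyl)methoxy]-8-methyl-2-phenyl-2,3-dihydro-4H-chromen-4-one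
Conditions: 8 (2 equiv), Pd(OCOCF3)2 (5 mol %), (S)-4-tert-butyl-2-(pyridin-2-yl)-4,5-dihydrooxazole (6 mol %), NH4PF6 (30 mol %), H2O (5 equiv), ClCH2CH2Cl, 60 °C
Reagents that add atoms: none
Why: Asymmetric conjugate addition of an arylboronic acid to a chromone under divalent palladium with a pyridine–oxazoline ligand: the phenyl–palladium species adds to C2 from the face left open by the tert-butyl group, which sets (2R), and the base-free, weakly acidic medium protects the new flavanone from ring opening.

Step 7
Reactants: 10 2-methylbut-3-en-2-ol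
Product: 11 tert-butyl 2-methylbut-3-en-2-yl carbonate
Conditions: n-BuLi (1.05 equiv), THF, 0 °C; then Boc2O (1.1 equiv), 0 → 25 °C
Reagents that add atoms: di-tert-butyl dicarbonate, CC(C)(C)OC(=O)OC(=O)OC(C)(C)C
Why: Acylation of the lithium alkoxide of a tertiary allylic alcohol with Boc2O, the usual access to a tertiary allyl carbonate.

Step 8
Reactants: 9 (2R)-5,7-dihydroxy-6-[(4-methoxyphenyl)methoxy]-8-methyl-2-phenyl-2,3-dihydro-4H-chromen-4-one; 11 tert-butyl 2-methylbut-3-en-2-yl carbonate
Product: 12 (2R,8R)-5-hydroxy-6-[(4-methoxyphenyl)methoxy]-8-methyl-8-(2-methylbut-3-en-2-yl)-2-phenyl-2,3-dihydro-4H-chromene-4,7(8H)-dione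
Conditions: 11 (1.2 equiv), [Ir(cod)Cl]2 (4 mol %), (S)-5-(dinaphtho[2,1-d:1',2'-f][1,3,2]dioxaphosphepin-4-yl)-5H-dibenzo[b,f]azepine (16 mol %), THF, 25 → 40 °C, no added base
Reagents that add atoms: none
Why: Proposed new method: oxidative addition of monovalent iridium to carbonate 11 releases CO2 and tert-butoxide, which deprotonates the acidic 7-OH; the phenoxide then attacks the more substituted terminus of the 1,1-dimethylallyl–iridium cation through C8, the only nucleophilic ring carbon that bears no oxygen, while O-allylation is reversible under the catalyst and the quaternary centre cannot re-aromatise, so the enolised diketone 12 should result, with the chiral P,olefin ligand expected to differentiate the faces of C8 and set (8R) independently of the remote C2; the closest known reactions are the reverse prenylation of 3-substituted indoles with dearomatisation under [Ir(cod)Cl]2/phosphoramidite catalysis and the allylic dearomatisation of naphthols and acylphloroglucinols by allyl–metal electrophiles.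

Step 9
Reactants: 12 (2R,8R)-5-hydroxy-6-[(4-methoxyphenyl)methoxy]-8-methyl-8-(2-methylbut-3-en-2-yl)-2-phenyl-2,3-dihydro-4H-chromene-4,7(8H)-dione
Product: 13 (2R,6R,8R)-6-[(4-methoxyphenyl)methoxy]-6,8-dimethyl-8-(2-methylbut-3-en-2-yl)-2-phenyl-2,3-dihydro-4H-chromene-4,5,7(6H,8H)-trione
Conditions: NaOMe (1.0 equiv), MeOH, 0 °C; then MeI (5 equiv), 0 → 25 °C
Reagents that add atoms: iodomethane, CI
Why: C-Alkylation of a cyclic β-diketone enolate, as in the C-methylation of acylphloroglucinols: the protic solvent shields the enolate oxygens, iodomethane attacks C6 from the ring face opposite the tert-alkyl arm on C8, so the C6 oxygen ends cis to the arm (6R), and the single equivalent of base leaves no methoxide to attack the non-enolisable product.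

Step 10
Reactants: 13 (2R,6R,8R)-6-[(4-methoxyphenyl)methoxy]-6,8-dimethyl-8-(2-methylbut-3-en-2-yl)-2-phenyl-2,3-dihydro-4H-chromene-4,5,7(6H,8H)-trione
Product: 14 3-{(2R,6R,8R)-6-[(4-methoxyphenyl)methoxy]-6,8-dimethyl-4,5,7-trioxo-2-phenyl-3,4,5,6,7,8-hexahydro-2H-chromen-8-yl}-3-methylbutanal
Conditions: PdCl2(PhCN)2 (12 mol %), CuCl2·2H2O (12 mol %), AgNO2 (6 mol %), O2 (1 atm), t-BuOH/MeNO2 (15:1), 25 °C
Reagents that add atoms: dioxygen, O=O
Why: Nitrite-modified, aldehyde-selective Wacker oxidation under divalent palladium, the known anti-Markovnikov oxidation of vinyl groups on quaternary carbons; ketones and the benzyl ether are tolerated, and the protected C6 oxygen cannot take part in oxypalladation.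

Step 11
Reactants: 14 3-{(2R,6R,8R)-6-[(4-methoxyphenyl)methoxy]-6,8-dimethyl-4,5,7-trioxo-2-phenyl-3,4,5,6,7,8-hexahydro-2H-chromen-8-yl}-3-methylbutanal
Product: 15 3-[(2R,6R,8R)-6-hydroxy-6,8-dimethyl-4,5,7-trioxo-2-phenyl-3,4,5,6,7,8-hexahydro-2H-chromen-8-yl]-3-methylbutanal
Conditions: DDQ (1.5 equiv), CH2Cl2/pH 7 phosphate buffer (10:1), 0 → 25 °C
Reagents that add atoms: none
Why: Oxidative cleavage of a 4-methoxybenzyl ether by DDQ in wet, buffered CH2Cl2, a neutral method that avoids the bases and nucleophiles that would attack the non-enolisable triketone or open ring C.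

Step 12
Reactants: 15 3-[(2R,6R,8R)-6-hydroxy-6,8-dimethyl-4,5,7-trioxo-2-phenyl-3,4,5,6,7,8-hexahydro-2H-chromen-8-yl]-3-methylbutanal
Product: 17 C1'-hydroxy lactol of the target (2R,5R,6S,8R,2'S; both C1' anomers), via aldol adduct 16 (not isolated)
Conditions: pyrrolidine (0.2 equiv), AcOH (0.4 equiv), CH2Cl2, 25 °C
Reagents that add atoms: none
Why: The pyrrolidine enamine (or the enol) of the C1' aldehyde adds through C2' to the C5 ketone, and the C6 hydroxyl then adds to the regenerated C1' aldehyde to give the lactol; every step is reversible and the acetate buffer is too weak to open ring C. The closest known reactions are amine-catalysed intramolecular aldol additions of keto aldehydes to 1-hydroxybicyclo[2.2.2]octane-2-carbaldehydes and aldol–lactolisation cascades. The carbocycle closes in the 6-(enolexo)-exo-trig mode to the bicyclo[2.2.2]octenone and the tetrahydrofuran in the 5-exo-trig mode. C5 is fixed by the tether, since C2' can reach the ketone only from the face of ring A that carries the arm, and C2' is settled thermodynamically, because only the epimer with C1' on the side of the C6 oxygen (cis to the arm since step 9) can lactolise while the other returns by enolisation or retro-aldol. The step needs C5 as the only acceptor and C2' as the only donor: C7 would give a four-membered ring, C4 lies trans to C8 across the C4a=C8a bond, C5 and C7 have no α-hydrogen, and C3 cannot reach C1'. Dehydration is excluded at the bridgehead C5, so the equilibria should drain into lactol 17.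

Step 13
Reactants: 17 C1'-hydroxy lactol of the target (2R,5R,6S,8R,2'S; both C1' anomers)
Product: 18 CNP0322161.2 (2R,5R,6S,8R,2'R)
Conditions: Et3SiH (5 equiv), BF3·OEt2 (2 equiv), CH2Cl2, −78 → −20 °C
Reagents that add atoms: none
Why: Ionic hydrogenation of a lactol: BF3·OEt2 ionises the anomeric hydroxyl to the C1' oxocarbenium ion, which Et3SiH reduces to the cyclic ether, while the tertiary C5 hydroxyl at the bridgehead cannot ionise and the ketones are left alone at low temperature.

**Compound list**

1 | 1-(6-hydroxy-2,3,4-trimethoxyphenyl)ethan-1-one | CC(=O)c1c(O)cc(OC)c(OC)c1OC | starting material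
2 | 1-(3-bromo-2-hydroxy-4,5,6-trimethoxyphenyl)ethan-1-one | CC(=O)c1c(O)c(Br)c(OC)c(OC)c1OC | intermediate
3 | 1-(2-hydroxy-4,5,6-trimethoxy-3-methylphenyl)ethan-1-one | CC(=O)c1c(O)c(C)c(OC)c(OC)c1OC | intermediate
4 | (E)-3-(dimethylamino)-1-(2-hydroxy-4,5,6-trimethoxy-3-methylphenyl)prop-2-en-1-one (enaminone, not isolated) | CN(C)/C=C/C(=O)c1c(O)c(C)c(OC)c(OC)c1OC | intermediate
5 | 5,6,7-trimethoxy-8-methyl-4H-chromen-4-one | O=c1ccoc2c(C)c(OC)c(OC)c(OC)c12 | intermediate
6 | 5,6,7-trihydroxy-8-methyl-4H-chromen-4-one | O=c1ccoc2c(C)c(O)c(O)c(O)c12 | intermediate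
7 | 5,7-dihydroxy-6-[(4-methoxyphenyl)methoxy]-8-methyl-4H-chromen-4-one | O=c1ccoc2c(C)c(O)c(OCc3ccc(OC)cc3)c(O)c12 | intermediate
8 | phenylboronic acid | OB(O)c1ccccc1 | starting material
9 | (2R)-5,7-dihydroxy-6-[(4-methoxyphenyl)methoxy]-8-methyl-2-phenyl-2,3-dihydro-4H-chromen-4-one | O=C1C[C@H](c2ccccc2)Oc2c(C)c(O)c(OCc3ccc(OC)cc3)c(O)c12 | intermediate
10 | 2-methylbut-3-en-2-ol | C=CC(C)(C)O | starting material
11 | tert-butyl 2-methylbut-3-en-2-yl carbonate | C=CC(C)(C)OC(=O)OC(C)(C)C | intermediate
12 | (2R,8R)-5-hydroxy-6-[(4-methoxyphenyl)methoxy]-8-methyl-8-(2-methylbut-3-en-2-yl)-2-phenyl-2,3-dihydro-4H-chromene-4,7(8H)-dione | C=CC(C)(C)[C@@]1(C)C(=O)C(OCc3ccc(OC)cc3)=C(O)C2=C1O[C@@H](c1ccccc1)CC2=O | intermediate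
13 | (2R,6R,8R)-6-[(4-methoxyphenyl)methoxy]-6,8-dimethyl-8-(2-methylbut-3-en-2-yl)-2-phenyl-2,3-dihydro-4H-chromene-4,5,7(6H,8H)-trione | C=CC(C)(C)[C@@]1(C)C(=O)[C@@](C)(OCc3ccc(OC)cc3)C(=O)C2=C1O[C@@H](c1ccccc1)CC2=O | intermediate
14 | 3-{(2R,6R,8R)-6-[(4-methoxyphenyl)methoxy]-6,8-dimethyl-4,5,7-trioxo-2-phenyl-3,4,5,6,7,8-hexahydro-2H-chromen-8-yl}-3-methylbutanal | O=CCC(C)(C)[C@@]1(C)C(=O)[C@@](C)(OCc3ccc(OC)cc3)C(=O)C2=C1O[C@@H](c1ccccc1)CC2=O | intermediate
15 | 3-[(2R,6R,8R)-6-hydroxy-6,8-dimethyl-4,5,7-trioxo-2-phenyl-3,4,5,6,7,8-hexahydro-2H-chromen-8-yl]-3-methylbutanal (precursor of the key step) | O=CCC(C)(C)[C@@]1(C)C(=O)[C@@](C)(O)C(=O)C2=C1O[C@@H](c1ccccc1)CC2=O | intermediate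
16 | aldol adduct (2R,5R,6S,8R,2'S): C2'–C5 bond closed to the bicyclo[2.2.2]octenone, C5 and C6 hydroxyls free, formyl C1' on C2' on the side of the C6 oxygen (not isolated) | CC1(C)[C@H](C=O)[C@]2(O)[C@](C)(O)C(=O)[C@@]1(C)C1=C2C(=O)C[C@H](c2ccccc2)O1 | intermediate
17 | C1'-hydroxy lactol of the target (2R,5R,6S,8R,2'S; both C1' anomers) | CC1(C)[C@@H]2C(O)O[C@]3(C)C(=O)[C@@]1(C)C1=C(C(=O)C[C@H](c4ccccc4)O1)[C@]23O | intermediate
18 | CNP0322161.2, (2R,5R,6S,8R,2'R): flavanone-derived bicyclo[2.2.2]octenone with C5 bridgehead hydroxyl, C7 ketone, C6 and C8 methyls, C3' gem-dimethyl and the C6–O–C1'H2–C2' tetrahydrofuran | CC1(C)[C@@H]2CO[C@]3(C)C(=O)[C@@]1(C)C1=C(C(=O)C[C@H](c4ccccc4)O1)[C@]23O | target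

**Step count and risks**

Total step count: 13. Longest linear sequence: 12 steps (steps 1 to 6 and 8 to 13; step 7 prepares the allyl donor).

Step 8 (carries the label). What may go wrong: O-allylation that does not revert, attack through the unsubstituted allyl terminus, or insufficient discrimination of the two faces of C8 by the catalyst. The fallback uses an aromatic Claisen rearrangement and sets out from triol 6. Alkylation of its monoanion (KHCO3, 1 equiv; 1-bromo-3-methylbut-2-ene, DMF) should go to the most acidic 7-OH and give 5,6-dihydroxy-8-methyl-7-(3-methylbut-2-enyloxy)chromen-4-one F1. 4-Methoxybenzyl chloride with K2CO3 then etherifies the remaining non-chelated 6-OH to give the 6-(4-methoxybenzyloxy) 7-prenyl ether F2. Conjugate addition of 8 under the conditions of step 6 gives the (2R)-flavanone prenyl ether F3. Heating F3 (toluene, 110 °C) should move the allyl group from O7 to the methyl-bearing ortho carbon C8 with allylic inversion ([3,3] shift); the dienone is retained because C8 is quaternary and the product is an enolised diketone. This gives 12 together with its C8 epimer F4; the two are diastereomers and are separated by chromatography. The route is rejoined at 12.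

Step 9. What may go wrong: methylation on an enolate oxygen instead of on C6, or poor facial selectivity at C6. The fallback sets out from 12 and builds the C6 carbinol by nucleophilic methyl addition instead of enolate alkylation. DDQ (2.2 equiv, wet CH2Cl2) removes the 4-methoxybenzyl group to give the 5,6-dihydroxy enediol F5 and oxidises it on to the vicinal 5,6,7-tricarbonyl compound F6. MeTi(OiPr)3 (THF, −78 °C) should add to the central, most electrophilic C6 carbonyl from the face opposite the C8 arm and give the 6-hydroxy-6-methyl trione F7 with the oxygen cis to the arm. The Wacker conditions of step 10 applied to F7 lead to 15, where the route is rejoined.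

Step 12. What may go wrong: an aldol equilibrium that lies on the side of the open keto aldehyde, addition of the amine to the vinylogous ester carbon C8a, or loss of configuration at C2 through opening of ring C. The fallback keeps the same two bond formations but uses a Mukaiyama aldol addition, and sets out from 15. TMSOTf/Et3N (CH2Cl2, −78 °C) gives the bis(trimethylsilyl) derivative F8 (C1' silyl enol ether and C6 silyl ether). TiCl4 (CH2Cl2, −78 °C) then promotes intramolecular addition of C2' to the C5 ketone, and aqueous acid work-up removes silicon and lets the C6 hydroxyl close onto C1'. The route is rejoined at 17.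

**Further compounds**

F1 | step 8 | 5,6-dihydroxy-8-methyl-7-[(3-methylbut-2-en-1-yl)oxy]-4H-chromen-4-one | O=c1ccoc2c(C)c(OCC=C(C)C)c(O)c(O)c12
F2 | step 8 | 5-hydroxy-6-[(4-methoxyphenyl)methoxy]-8-methyl-7-[(3-methylbut-2-en-1-yl)oxy]-4H-chromen-4-one | O=c1ccoc2c(C)c(OCC=C(C)C)c(OCc3ccc(OC)cc3)c(O)c12
F3 | step 8 | (2R)-5-hydroxy-6-[(4-methoxyphenyl)methoxy]-8-methyl-7-[(3-methylbut-2-en-1-yl)oxy]-2-phenyl-2,3-dihydro-4H-chromen-4-one | O=C1C[C@H](c2ccccc2)Oc2c(C)c(OCC=C(C)C)c(OCc3ccc(OC)cc3)c(O)c12
F4 | step 8 | (2R,8S)-5-hydroxy-6-[(4-methoxyphenyl)methoxy]-8-methyl-8-(2-methylbut-3-en-2-yl)-2-phenyl-2,3-dihydro-4H-chromene-4,7(8H)-dione (C8 epimer of 12) | C=CC(C)(C)[C@]1(C)C(=O)C(OCc3ccc(OC)cc3)=C(O)C2=C1O[C@@H](c1ccccc1)CC2=O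
F5 | step 9 | (2R,8R)-5,6-dihydroxy-8-methyl-8-(2-methylbut-3-en-2-yl)-2-phenyl-2,3-dihydro-4H-chromene-4,7(8H)-dione | C=CC(C)(C)[C@@]1(C)C(=O)C(O)=C(O)C2=C1O[C@@H](c1ccccc1)CC2=O
F6 | step 9 | (2R,8R)-8-methyl-8-(2-methylbut-3-en-2-yl)-2-phenyl-2,3-dihydro-4H-chromene-4,5,6,7(8H)-tetrone | C=CC(C)(C)[C@@]1(C)C(=O)C(=O)C(=O)C2=C1O[C@@H](c1ccccc1)CC2=O
F7 | step 9 | (2R,6R,8R)-6-hydroxy-6,8-dimethyl-8-(2-methylbut-3-en-2-yl)-2-phenyl-2,3-dihydro-4H-chromene-4,5,7(6H,8H)-trione | C=CC(C)(C)[C@@]1(C)C(=O)[C@@](C)(O)C(=O)C2=C1O[C@@H](c1ccccc1)CC2=O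
F8 | step 12 | bis(trimethylsilyl) derivative of 15 (C1' trimethylsilyl enol ether, C6 trimethylsilyl ether) | C[Si](C)(C)OC=CC(C)(C)[C@@]1(C)C(=O)[C@@](C)(O[Si](C)(C)C)C(=O)C2=C1O[C@@H](c1ccccc1)CC2=O
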